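Target and substrate cannot make up the whole charge of the larch flask, for at 40.0 h their readings leave 30.0 % unaccounted for.

in all of them: initiator 15 mol%
- larch: substrate 0.10 M; partner 1.2 equiv; temperature 25 °C; the very flask that is asked about, followed so far
- ash: substrate 0.050 M; partner 1.2 equiv; temperature 20 °C; run made earlier
- flask: substrate 0.10 M; partner 1.20 equiv; temperature 25 °C; time 40 h

larch run (percent of the substrate charged)

| time / h | target / % | substrate / % |
|---|---|---|
| 4.00 | 31.6 | 57.3 |
| 10.0 | 46.1 | 29.7 |
| 20.0 | 52.5 | 19.3 |
| 30.0 | 51.5 | 19.1 |
| 40.0 | 52.3 | 17.7 |

ash run (percent of the substrate charged)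

| time / min | target / % | substrate / % |
|---|---|---|
| 20.0 | 0.4 | 96.2 |
| 40.0 | 3.2 | 97.7 |
| 60.0 | 5.0 | 93.6 |
| 80.0 | 6.3 | 90.9 |
| 90.0 | 4.9 | 90.9 |

(readings scatter by 1 percentage point)

- dawn: at 40 h add substrate, 50.0 % of the amount charged, then wait 20 h
- spring: change nothing and wait 20 h more
- summer: at 40 h add partner, 100 % of the amount charged, then wait 20 h
- autumn: at 40 h raise the temperature by 20 K, then wait 20 h

- additions leave the volume as it is
- a reading or a percentage of target counts all its forms, free or not

- target, in percent of the substrate first charged, at 40 h
- which option adds most target ("none" when 2 percentage points or less is all one gets) (dawn / spring / summer / autumn / none)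
- target present, in percent of the substrate first charged, after spring
- target present, in percent of the substrate first charged, after autumn

If each initiator starts two chains and each chain keeps one substrate, the loss tends to the chain toll W, twice the initiator loading in percent of the substrate 30.0 %, and the larch flask's missing share is close to it. The 11.1 % missing at 4.00 h gives the toll a reading of its paying rate, 0.116 /h, so my estimate of the toll still unpaid in the larch flask at 40 h is 0.3 percentage points, a rough figure that rests on one scattered reading.

Target per point of toll, the kinetic chain length y, reads 2.85 up to 4.00 h but, with 24.2 % missing at 10.0 h, 1.07 from then to 40.0 h. At fixed partner, chains ending in pairs should lengthen as initiation thins, so this fall suggests that partner, charged at 1.20 equiv against 52.3 % of target, is failing by some other route. My reckoning therefore keeps the mean of the last 3 readings, 52.1 %, and picks summer: with y restored and lengthened by the square root of the fall in initiation, the estimated unpaid toll buys about 8.5 points, above the margin.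

The forecast gives 52.1 %, 52.2 %, 52.6 % and none, holding that “Without initiator, more substrate or partner does nothing”.

The flask gives 52.0 %, 51.9 % after spring, 48.6 % after autumn, and summer as best, with 5.1 points gained.

    partner + chain carrier → target + initiating radical (k = 2400 /M/min, Ea = 46.0 kJ/mol)
    substrate + initiating radical → chain carrier (k = 5600 /M/min, Ea = 44.0 kJ/mol)
    initiator → 2 initiating radical (k = 0.00220 /min, Ea = 104 kJ/mol)
    crystals ⇌ target, rate k4*(cs4 - [target]) while solid is left; crystals form when [target] > cs4 (solubility = 32.0 mM, k = 0.220 /min)
    2 chain carrier → ended chains (k = 1.00 × 10⁶ /M/s, Ea = 8.00 kJ/mol)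
    target → over-reaction product (k = 4.30 × 10⁻⁶ /min, Ea = 119 kJ/mol)
    partner → decomposed reagent (k = 0.00160 /min, Ea = 106 kJ/mol)
    (constants at 25 °C)

At 40.0 h the flask holds 0.478 % of its partner beside 17.8 % of its substrate, and ended chains stand at 29.8 %, close to the toll. The 0.51 % of initiator left is a remaining toll of 0.15 points, and summer's gain stands at 33.5 times that remaining toll.

In the neighbour flask with 6 mol% of initiator, the toll is 12.0 %, so target and substrate should share 88.0 %. That flask holds 11.9 % of ended chains, 37.7 % of target and 50.0 % of substrate.

(The data were computed with constants of no real substance, noise included.)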